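**Retrosynthetic overview**
1. Target 19 ← global O-demethylation of octamethyl ether 18; no stereocentre is touched.
2. 18 ← C3'–C4' bond plus lactone B (formed second): Michael addition/lactonisation of the chiral azolium enolate of α-chloroaldehyde 16 (ring A in place) onto o-quinone methide 17. This is the key fragment union.
3. 16 ← aldehyde 15 ← allyl lactone 14 ← the same Michael/lactonisation of 2-chloropent-4-enal 12 onto o-quinone methide 13 (lactone A formed first).
4. 13 and 17 ← sulfones 4 and 10 ← salicylaldehydes 1 and 8 plus 4-MeOC6H4MgBr; 8 ← 3,4,5-trimethoxyphenol.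

Assumption: the target is (3S,4R,3'S,4'R) with both lactone rings 3,4-cis as encoded; NHC*·HCl = (5aS,10bR)-N-mesityl aminoindanol-derived triazolium chloride (Bode precatalyst), taken to give the (4R) series – if the first annulation shows the opposite sense, the (5aR,10bS) salt is used in steps 7 and 10.

**Step 1**
Reactants: 1 2-hydroxy-4,6-dimethoxybenzaldehyde; 2 4-methoxyphenylmagnesium bromide
Product: 4 2-[(4-methoxyphenyl)(4-methylbenzenesulfonyl)methyl]-3,5-dimethoxyphenol (racemic), via benzhydrol 3 (not isolated)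
Conditions: 2 (2.5 equiv), THF, 0 °C→rt; pH 7 buffer; crude 3, p-TolSO2Na (2 equiv), HCO2H, CH2Cl2/H2O, rt
Reagents that add atoms: sodium p-toluenesulfinate, Cc1ccc(cc1)S(=O)[O-].[Na+]
Why: Grignard 1,2-addition to the phenoxide-aldehyde gives the labile benzhydrol, whose doubly activated benzylic OH ionises under mild acid and is trapped at sulfur by sulfinate (SN1 sulfonylation) to give a storable o-quinone-methide precursor; the racemic centre is planarised later.

**Step 2**
Reactants: 5 3,4,5-trimethoxyphenol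
Product: 6 2-hydroxy-4,5,6-trimethoxybenzaldehyde
Conditions: (CH2O)n (6 equiv), MgCl2 (1.5 equiv), Et3N (3.75 equiv), MeCN, reflux; 1 M HCl
Reagents that add atoms: paraformaldehyde (formaldehyde), C=O
Why: Magnesium-phenoxide-directed ortho-formylation (Casnati–Skattebøl) is strictly ortho-selective and the two ortho positions of 5 are equivalent.

**Step 3**
Reactants: 6 2-hydroxy-4,5,6-trimethoxybenzaldehyde
Product: 7 3-bromo-2-hydroxy-4,5,6-trimethoxybenzaldehyde
Conditions: NBS (1.05 equiv), MeCN, 0 °C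
Reagents that add atoms: N-bromosuccinimide, O=C1CCC(=O)N1Br
Why: Electrophilic aromatic bromination can only go to the single free ring position, which is ortho to the phenol and strongly activated.

**Step 4**
Reactants: 7 3-bromo-2-hydroxy-4,5,6-trimethoxybenzaldehyde
Product: 8 2-hydroxy-3,4,5,6-tetramethoxybenzaldehyde
Conditions: NaOMe (6 equiv), CuBr (20 mol %), DMF/MeOH, 110 °C; 1 M HCl
Reagents that add atoms: sodium methoxide, C[O-].[Na+]
Why: Copper-catalysed Ullmann-type methoxylation of an ortho-bromophenoxide (the 5-bromovanillin → syringaldehyde reaction type) replaces Br by OMe while the aldehyde is deactivated as its phenoxide.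

**Step 5**
Reactants: 8 2-hydroxy-3,4,5,6-tetramethoxybenzaldehyde; 2 4-methoxyphenylmagnesium bromide
Product: 10 2,3,4,5-tetramethoxy-6-[(4-methoxyphenyl)(4-methylbenzenesulfonyl)methyl]phenol (racemic), via benzhydrol 9 (not isolated)
Conditions: 2 (2.5 equiv), THF, 0 °C→rt; pH 7 buffer; crude 9, p-TolSO2Na (2 equiv), HCO2H, CH2Cl2/H2O, rt
Reagents that add atoms: sodium p-toluenesulfinate, Cc1ccc(cc1)S(=O)[O-].[Na+]
Why: Same Grignard addition/SN1 sulfonylation as step 1, giving the second o-quinone-methide precursor with no stereochemical demand.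

**Step 6**
Reactants: 11 pent-4-enal
Product: 12 2-chloropent-4-enal (racemic)
Conditions: NCS (1.0 equiv), DL-proline (10 mol %), CH2Cl2, 0 °C→rt; pentane, filter; used as solution
Reagents that add atoms: N-chlorosuccinimide, O=C1CCC(=O)N1Cl
Why: Enamine-catalysed α-chlorination of an aldehyde (Jørgensen type) stops at monochlorination, and its racemic centre is erased when the enolate forms in step 7.

**Step 7**
Reactants: 4 2-[(4-methoxyphenyl)(4-methylbenzenesulfonyl)methyl]-3,5-dimethoxyphenol; 12 2-chloropent-4-enal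
Product: 14 (3R,4R)-5,7-dimethoxy-4-(4-methoxyphenyl)-3-(prop-2-en-1-yl)-3,4-dihydro-2H-chromen-2-one, via o-quinone methide 13 (not isolated)
Conditions: 4, K2CO3 (2 equiv), CH2Cl2, 4 Å MS, rt, filter under Ar; then 12 (2 equiv), NHC*·HCl (10 mol %), Et3N (1.5 equiv), EtOAc, 0 °C→rt
Reagents that add atoms: none
Why: Base expels sulfinate to give o-quinone methide 13, and the carbene turns 12 (loss of HCl from the Breslow intermediate) into a chiral (Z)-azolium enolate that undergoes Michael addition to 13 and lactonisation (formal endo [4+2], Bode type); the catalyst shields one enolate face and the closed endo transition state gives the 3,4-cis (3R,4R) lactone.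

**Step 8**
Reactants: 14 (3R,4R)-5,7-dimethoxy-4-(4-methoxyphenyl)-3-(prop-2-en-1-yl)-3,4-dihydro-2H-chromen-2-one
Product: 15 2-[(3R,4R)-5,7-dimethoxy-4-(4-methoxyphenyl)-2-oxo-3,4-dihydro-2H-chromen-3-yl]acetaldehyde
Conditions: OsO4 (2 mol %), NaIO4 (4 equiv), 2,6-lutidine (2 equiv), dioxane/H2O 3:1, rt
Reagents that add atoms: osmium tetroxide, O=[Os](=O)(=O)=O; sodium periodate, [Na+].[O-]I(=O)(=O)=O
Why: Lemieux–Johnson oxidative cleavage acts only on the terminal alkene under near-neutral conditions, so the epimerisable cis-lactone and the electron-rich arenes are untouched.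

**Step 9**
Reactants: 15 2-[(3R,4R)-5,7-dimethoxy-4-(4-methoxyphenyl)-2-oxo-3,4-dihydro-2H-chromen-3-yl]acetaldehyde
Product: 16 (2RS)-2-chloro-2-[(3R,4R)-5,7-dimethoxy-4-(4-methoxyphenyl)-2-oxo-3,4-dihydro-2H-chromen-3-yl]acetaldehyde (epimers at C–Cl)
Conditions: NCS (1.05 equiv), DL-proline (10 mol %), CH2Cl2, 0 °C; used crude
Reagents that add atoms: N-chlorosuccinimide, O=C1CCC(=O)N1Cl
Why: Enamine-catalysed α-chlorination is faster than arene chlorination by un-activated NCS and is non-basic, so C3/C4 are untouched; the C–Cl centre becomes the planar enolate carbon in step 10.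

**Step 10**
Reactants: 16 (2RS)-2-chloro-2-[(3R,4R)-5,7-dimethoxy-4-(4-methoxyphenyl)-2-oxo-3,4-dihydro-2H-chromen-3-yl]acetaldehyde; 10 2,3,4,5-tetramethoxy-6-[(4-methoxyphenyl)(4-methylbenzenesulfonyl)methyl]phenol
Product: 18 (3S,3'S,4R,4'R)-5,5',6',7,7',8'-hexamethoxy-4,4'-bis(4-methoxyphenyl)-[3,3'-bichromane]-2,2'-dione, via o-quinone methide 17 (not isolated)
Conditions: 10 (1.5 equiv), K2CO3 (3 equiv), CH2Cl2, 4 Å MS, rt, filter under Ar; then 16, NHC*·HCl (20 mol %), Et3N (1.2 equiv), EtOAc/CH2Cl2, −20→0 °C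
Reagents that add atoms: none
Why: The same azolium-enolate Michael addition/lactonisation now joins the ring-A fragment to o-quinone methide 17 through the C3'–C4' bond; the catalyst again fixes the enolate face and the endo closure gives the second cis-lactone as (3'S,4'R), while the weak base and low temperature leave C3 untouched.

**Step 11**
Reactants: 18 (3S,3'S,4R,4'R)-5,5',6',7,7',8'-hexamethoxy-4,4'-bis(4-methoxyphenyl)-[3,3'-bichromane]-2,2'-dione
Product: 19 (3S,3'S,4R,4'R)-5,5',6',7,7',8'-hexahydroxy-4,4'-bis(4-hydroxyphenyl)-[3,3'-bichromane]-2,2'-dione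
Conditions: BBr3 (20 equiv), CH2Cl2, −78 °C→rt, Ar; ice/degassed 1 M HCl (ascorbic acid), EtOAc
Reagents that add atoms: none
Why: Lewis-acid ether cleavage via aryloxy-dibromoboranes removes all eight methyl groups without base, so the two lactone α-centres are not enolised and the aryl lactones survive or re-close on the acidic work-up.

**Compound list**
1 | 2-hydroxy-4,6-dimethoxybenzaldehyde | O=Cc1c(O)cc(OC)cc1OC | starting material
2 | 4-methoxyphenylmagnesium bromide | COc1ccc([Mg]Br)cc1 | starting material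
3 | 2-[hydroxy(4-methoxyphenyl)methyl]-3,5-dimethoxyphenol (racemic) | OC(c1ccc(OC)cc1)c1c(O)cc(OC)cc1OC | intermediate
4 | 2-[(4-methoxyphenyl)(4-methylbenzenesulfonyl)methyl]-3,5-dimethoxyphenol (racemic) | Cc1ccc(cc1)S(=O)(=O)C(c1ccc(OC)cc1)c1c(O)cc(OC)cc1OC | intermediate
5 | 3,4,5-trimethoxyphenol | COc1cc(O)cc(OC)c1OC | starting material
6 | 2-hydroxy-4,5,6-trimethoxybenzaldehyde | O=Cc1c(O)cc(OC)c(OC)c1OC | intermediate
7 | 3-bromo-2-hydroxy-4,5,6-trimethoxybenzaldehyde | O=Cc1c(O)c(Br)c(OC)c(OC)c1OC | intermediate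
8 | 2-hydroxy-3,4,5,6-tetramethoxybenzaldehyde | O=Cc1c(O)c(OC)c(OC)c(OC)c1OC | intermediate
9 | 2-[hydroxy(4-methoxyphenyl)methyl]-3,4,5,6-tetramethoxyphenol (racemic) | OC(c1ccc(OC)cc1)c1c(O)c(OC)c(OC)c(OC)c1OC | intermediate
10 | 2,3,4,5-tetramethoxy-6-[(4-methoxyphenyl)(4-methylbenzenesulfonyl)methyl]phenol (racemic) | Cc1ccc(cc1)S(=O)(=O)C(c1ccc(OC)cc1)c1c(O)c(OC)c(OC)c(OC)c1OC | intermediate
11 | pent-4-enal | C=CCCC=O | starting material
12 | 2-chloropent-4-enal (racemic) | C=CCC(Cl)C=O | intermediate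
13 | 3,5-dimethoxy-6-[(4-methoxyphenyl)methylidene]cyclohexa-2,4-dien-1-one | O=C1C=C(OC)C=C(OC)C1=Cc1ccc(OC)cc1 | intermediate
14 | (3R,4R)-5,7-dimethoxy-4-(4-methoxyphenyl)-3-(prop-2-en-1-yl)-3,4-dihydro-2H-chromen-2-one | O=C1Oc2cc(OC)cc(OC)c2[C@@H](c2ccc(OC)cc2)[C@H]1CC=C | intermediate
15 | 2-[(3R,4R)-5,7-dimethoxy-4-(4-methoxyphenyl)-2-oxo-3,4-dihydro-2H-chromen-3-yl]acetaldehyde | O=C1Oc2cc(OC)cc(OC)c2[C@@H](c2ccc(OC)cc2)[C@H]1CC=O | intermediate
16 | (2RS)-2-chloro-2-[(3R,4R)-5,7-dimethoxy-4-(4-methoxyphenyl)-2-oxo-3,4-dihydro-2H-chromen-3-yl]acetaldehyde | O=C1Oc2cc(OC)cc(OC)c2[C@@H](c2ccc(OC)cc2)[C@H]1C(Cl)C=O | intermediate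
17 | 2,3,4,5-tetramethoxy-6-[(4-methoxyphenyl)methylidene]cyclohexa-2,4-dien-1-one | O=C1C(OC)=C(OC)C(OC)=C(OC)C1=Cc1ccc(OC)cc1 | intermediate
18 | (3S,3'S,4R,4'R)-5,5',6',7,7',8'-hexamethoxy-4,4'-bis(4-methoxyphenyl)-[3,3'-bichromane]-2,2'-dione | O=C1Oc2cc(OC)cc(OC)c2[C@@H](c2ccc(OC)cc2)[C@H]1[C@H]1C(=O)Oc2c(OC)c(OC)c(OC)c(OC)c2[C@H]1c1ccc(OC)cc1 | intermediate
19 | (3S,3'S,4R,4'R)-5,5',6',7,7',8'-hexahydroxy-4,4'-bis(4-hydroxyphenyl)-[3,3'-bichromane]-2,2'-dione | O=C1Oc2cc(O)cc(O)c2[C@@H](c2ccc(O)cc2)[C@H]1[C@H]1C(=O)Oc2c(O)c(O)c(O)c(O)c2[C@H]1c1ccc(O)cc1 | target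

**Totals**
Total steps: 11. Longest linear sequence: 6 steps (2 → 3 → 4 → 5 → 10 → 11; the branches through steps 1 or 6 are also 6).

**Three steps most likely to fail**

Step 10 (key union). The enolate is β-branched, the o-quinone methide carries a peri-methoxy group, and catalyst control may be mismatched with the existing C3/C4 centres. Compound 16 can also lose HCl through the lactone α-position, which would scramble C3. The fallback takes the acidic lactone out of the substrate and closes ring A last. Setting out from 14, methanolysis and O-methylation (NaOMe, MeOH, 0 °C; then MeI) give methyl (2R)-2-[(R)-(4-methoxyphenyl)(2,4,6-trimethoxyphenyl)methyl]pent-4-enoate F1. Lemieux–Johnson cleavage gives methyl (2R)-2-[(R)-(4-methoxyphenyl)(2,4,6-trimethoxyphenyl)methyl]-4-oxobutanoate F2. NCS/DL-proline gives methyl (2R)-3-chloro-2-[(R)-(4-methoxyphenyl)(2,4,6-trimethoxyphenyl)methyl]-4-oxobutanoate F3. The same azolium-enolate Michael addition/lactonisation with 17 (from 10) gives methyl (2S,3R)-3-(4-methoxyphenyl)-2-[(3S,4R)-5,6,7,8-tetramethoxy-4-(4-methoxyphenyl)-2-oxo-3,4-dihydro-2H-chromen-3-yl]-3-(2,4,6-trimethoxyphenyl)propanoate F4. BBr3 then cleaves the nine aryl methyl ethers, and the freed ortho-phenol lactonises onto the methyl ester on acidic work-up (TFA in degassed MeCN if needed), coming back to the route at 19.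

Step 7 (first annulation). The cis-selectivity and enantioselectivity of the carbene annulation are not secured for an o-quinone methide with a peri-methoxy group. The fallback sets C4 by conjugate arylation and C3 by kinetic protonation. Setting out from 1, Wittig olefination/lactonisation with ethyl (triphenylphosphoranylidene)acetate (PhNEt2, reflux) gives 5,7-dimethoxy-2H-chromen-2-one F5. Rh(acac)(C2H4)2/(R)-Segphos-catalysed addition of 4-methoxyphenylboronic acid (Hayashi–Miyaura, dioxane/H2O, 60 °C; sense as in the 4-arylchroman-2-one precedent) gives (4R)-5,7-dimethoxy-4-(4-methoxyphenyl)-3,4-dihydro-2H-chromen-2-one F6. LiHMDS/allyl bromide (THF, −78 °C) alkylates anti to the pseudo-axial 4-aryl group to give trans-(3S,4R)-5,7-dimethoxy-4-(4-methoxyphenyl)-3-(prop-2-en-1-yl)-3,4-dihydro-2H-chromen-2-one F7. Re-enolisation (LiHMDS, −78 °C) and kinetic protonation with 2,6-di-tert-butylphenol, again anti to the aryl group, inverts C3 and comes back to the route at 14.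

Step 11 (global demethylation). Cleavage of eight ethers may be incomplete, and the tetrahydroxybenzene ring of the product is very air-sensitive, which makes direct isolation difficult. The fallback isolates through a protected derivative. Setting out from 18, BBr3 is used as before but the crude polyphenol is peracetylated directly (Ac2O, pyridine, 0 °C) to (3S,3'S,4R,4'R)-2,2'-dioxo-4,4'-bis(4-acetoxyphenyl)-[3,3'-bichromane]-5,5',6',7,7',8'-hexayl hexaacetate F8, which is air-stable and can be purified on silica. Mild transesterification of the eight aryl acetates (NH4OAc, aq. MeOH, rt, Ar), followed by brief TFA treatment to re-close any opened lactone, comes back to the route at 19.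

**Further compounds**
F1 | step 10 | methyl (2R)-2-[(R)-(4-methoxyphenyl)(2,4,6-trimethoxyphenyl)methyl]pent-4-enoate | COc1cc(OC)cc(OC)c1[C@@H](c1ccc(OC)cc1)[C@H](C(=O)OC)CC=C
F2 | step 10 | methyl (2R)-2-[(R)-(4-methoxyphenyl)(2,4,6-trimethoxyphenyl)methyl]-4-oxobutanoate | COc1cc(OC)cc(OC)c1[C@@H](c1ccc(OC)cc1)[C@H](C(=O)OC)CC=O
F3 | step 10 | methyl (2R)-3-chloro-2-[(R)-(4-methoxyphenyl)(2,4,6-trimethoxyphenyl)methyl]-4-oxobutanoate (epimers at C3) | COc1cc(OC)cc(OC)c1[C@@H](c1ccc(OC)cc1)[C@H](C(=O)OC)C(Cl)C=O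
F4 | step 10 | methyl (2S,3R)-3-(4-methoxyphenyl)-2-[(3S,4R)-5,6,7,8-tetramethoxy-4-(4-methoxyphenyl)-2-oxo-3,4-dihydro-2H-chromen-3-yl]-3-(2,4,6-trimethoxyphenyl)propanoate | COc1cc(OC)cc(OC)c1[C@@H](c1ccc(OC)cc1)[C@H](C(=O)OC)[C@H]1C(=O)Oc2c(OC)c(OC)c(OC)c(OC)c2[C@H]1c1ccc(OC)cc1
F5 | step 7 | 5,7-dimethoxy-2H-chromen-2-one | COc1cc(OC)c2ccc(=O)oc2c1
F6 | step 7 | (4R)-5,7-dimethoxy-4-(4-methoxyphenyl)-3,4-dihydro-2H-chromen-2-one | O=C1Oc2cc(OC)cc(OC)c2[C@@H](c2ccc(OC)cc2)C1
F7 | step 7 | (3S,4R)-5,7-dimethoxy-4-(4-methoxyphenyl)-3-(prop-2-en-1-yl)-3,4-dihydro-2H-chromen-2-one | O=C1Oc2cc(OC)cc(OC)c2[C@@H](c2ccc(OC)cc2)[C@@H]1CC=C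
F8 | step 11 | (3S,3'S,4R,4'R)-2,2'-dioxo-4,4'-bis(4-acetoxyphenyl)-[3,3'-bichromane]-5,5',6',7,7',8'-hexayl hexaacetate | O=C1Oc2cc(OC(C)=O)cc(OC(C)=O)c2[C@@H](c2ccc(OC(C)=O)cc2)[C@H]1[C@H]1C(=O)Oc2c(OC(C)=O)c(OC(C)=O)c(OC(C)=O)c(OC(C)=O)c2[C@H]1c1ccc(OC(C)=O)cc1
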